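**Retrosynthetic overview**
1. Target ⇐ pentacyclic C6 ketone; the late steps are hydride reduction to the axial C6 alcohol, acetylation, oxidation at C5′ and debenzylation.
2. Pentacyclic ketone ⇐ monocyclic trienone by one cationic cascade forming C9–C10 (ring B), C8–C14 (ring C) and C13–O (oxolane). The strategy rests on the C6 carbonyl oxygen, C10, C8 and C13 lying on one 1,5,9-polyene path (C5=C10 enone, E-C8=C9, C13=C14H2) that ends at the C3′ hydroxyl, which is cis-1,3 to C13 on ring E.
3. Trienone ⇐ ring-E bicyclic lactone (C13 is the lactone carbonyl) + ring-A homoallylic iodide (C6–C12), joined by alkyllithium addition, then Wittig methylenation and oxidation at C6. In the lactone C1′–C4′ are all cis and the C5′ silyl ether is trans, so that it cannot reach the C13 cation.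
4. Lactone ⇐ asymmetric Diels–Alder (C1′, C2′), epoxide-opening lactonisation (C3′), enol-triflate methylation and exo hydroboration (C4′, C5′). Iodide ⇐ β-cyclocitral by propargylation and carboalumination.
5. Ring order: A (bought), E (Diels–Alder), then B, C and the oxolane together in the key step.

Key step: step 19

Numbering: decalin C1–C10 (gem-dimethyl on C4, oxygen on C6, methyls on C8 and C10); ring C = C8, C9, C11–C14 with spiro C13; ring E = C1′ (on C13), C2′ (benzyloxy), C3′ (ether oxygen), C4′ (methyl), C5′, C6′.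
Assumption: the (R,R) ligand in step 1 is taken to give the (1R,2S) adduct (its antipode is used if the sense is the other way); C6 is carried as both epimers from step 11 to step 17 because step 18 removes this centre.

**Fragment 1: ring-E lactone**

Step 1
Reactants: 1 (E)-buta-1,3-dien-1-yl acetate; 2 3-acryloyl-1,3-oxazolidin-2-one
Product: 3 3-[(1R,2S)-2-acetoxycyclohex-3-ene-1-carbonyl]-1,3-oxazolidin-2-one (cis adduct)
Conditions: [Cu((R,R)-t-Bu-box)](SbF6)2 (5 mol%; t-Bu-box = 2,2′-(propane-2,2-diyl)bis(4-tert-butyl-4,5-dihydrooxazole)), CH2Cl2, −20 °C to rt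
Reagents that add atoms: none
Why: Catalytic asymmetric Diels–Alder reaction: the acrylimide chelated to the bis(oxazoline) complex of divalent copper reacts with the 1-acyloxydiene ortho- and endo-selectively, so the endo rule makes C1′ and C2′ cis and the ligand fixes their absolute sense.

Step 2
Reactants: 3 3-[(1R,2S)-2-acetoxycyclohex-3-ene-1-carbonyl]-1,3-oxazolidin-2-one
Product: 4 (1R,2S)-2-hydroxycyclohex-3-ene-1-carboxylic acid
Conditions: LiOH, H2O2, THF/H2O, 0 °C to rt; Na2SO3; HCl to pH 2
Reagents that add atoms: hydrogen peroxide (as LiOOH), OO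
Why: Hydroperoxide cleavage of the N-acyloxazolidinone at the exocyclic carbonyl and saponification of the acetate, both mild enough to leave the cis C1′/C2′ pair untouched because the carboxylate formed cannot enolise.

Step 3
Reactants: 4 (1R,2S)-2-hydroxycyclohex-3-ene-1-carboxylic acid
Product: 5 benzyl (1R,2S)-2-(benzyloxy)cyclohex-3-ene-1-carboxylate
Conditions: BnOC(=NH)CCl3 (2.4 equiv), TfOH (5 mol%), CH2Cl2/cyclohexane, 0 °C
Reagents that add atoms: benzyl 2,2,2-trichloroacetimidate, N=C(OCc1ccccc1)C(Cl)(Cl)Cl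
Why: Acid-catalysed benzylation with the trichloroacetimidate esterifies the acid and etherifies the allylic alcohol without base, which avoids epimerisation at C1′ and β-elimination.

Step 4
Reactants: 5 benzyl (1R,2S)-2-(benzyloxy)cyclohex-3-ene-1-carboxylate
Product: 6 benzyl 2-(benzyloxy)-3,4-epoxycyclohexane-1-carboxylate (ester and benzyloxy cis; epoxide on the opposite face)
Conditions: mCPBA, CH2Cl2, 0 °C
Reagents that add atoms: mCPBA (3-chloroperoxybenzoic acid), OOC(=O)c1cccc(Cl)c1
Why: Prilezhaev epoxidation; the peracid approaches the alkene face opposite the cis C1′ ester and C2′ benzyloxy groups, so the epoxide is trans to both.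

Step 5
Reactants: 6 benzyl 2-(benzyloxy)-3,4-epoxycyclohexane-1-carboxylate
Product: 8 (1R,4R,5S,8R)-8-(benzyloxy)-4-hydroxy-6-oxabicyclo[3.2.1]octan-7-one, via epoxy acid 7 (not isolated)
Conditions: LiOH, THF/H2O, 0 °C to rt; HCl to pH 5–6, 45 °C
Reagents that add atoms: lithium hydroxide, [Li+].[OH-]
Why: Saponification followed by intramolecular 5-exo opening of the epoxide by the carboxylate (epoxide-opening lactonisation) with inversion at C3′, so the C3′ oxygen is delivered from the face of C1′ and the 1,3-cis bridge is guaranteed while the C4′ hydroxyl stays on the exo face.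

Step 6
Reactants: 8 (1R,4R,5S,8R)-8-(benzyloxy)-4-hydroxy-6-oxabicyclo[3.2.1]octan-7-one
Product: 9 (1R,5R,8R)-8-(benzyloxy)-6-oxabicyclo[3.2.1]octane-4,7-dione
Conditions: Dess–Martin periodinane, CH2Cl2, rt
Reagents that add atoms: none
Why: Dess–Martin oxidation of the secondary alcohol; the neighbouring C3′ is a bridgehead and cannot epimerise.

Step 7
Reactants: 9 (1R,5R,8R)-8-(benzyloxy)-6-oxabicyclo[3.2.1]octane-4,7-dione
Product: 11 (1R,5R,8R)-8-(benzyloxy)-7-oxo-6-oxabicyclo[3.2.1]oct-3-en-4-yl trifluoromethanesulfonate, via potassium enolate 10 (not isolated)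
Conditions: KN(SiMe3)2, THF, −78 °C; PhNTf2, −78 to 0 °C; aq NH4Cl
Reagents that add atoms: N-phenylbis(trifluoromethanesulfonimide), O=S(=O)(N(c1ccccc1)S(=O)(=O)C(F)(F)F)C(F)(F)F
Why: Enol triflate formation from the enolate, which can only form towards C5′ because C3′ and the lactone α-carbon C1′ are bridgeheads (Bredt).

Step 8
Reactants: 11 (1R,5R,8R)-8-(benzyloxy)-7-oxo-6-oxabicyclo[3.2.1]oct-3-en-4-yl trifluoromethanesulfonate
Product: 12 (1R,5S,8R)-8-(benzyloxy)-4-methyl-6-oxabicyclo[3.2.1]oct-3-en-7-one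
Conditions: MeMgBr (slow addition), Fe(acac)3 (5 mol%), THF/NMP, −30 °C
Reagents that add atoms: methylmagnesium bromide, C[Mg]Br
Why: Iron-catalysed Kumada-type cross-coupling of the enol triflate with the methyl Grignard reagent, fast enough at −30 °C to spare the lactone, places the methyl on C4′ and fixes the alkene at C4′=C5′.

Step 9
Reactants: 12 (1R,5S,8R)-8-(benzyloxy)-4-methyl-6-oxabicyclo[3.2.1]oct-3-en-7-one
Product: 14 (1R,3R,4S,5S,8R)-8-(benzyloxy)-3-hydroxy-4-methyl-6-oxabicyclo[3.2.1]octan-7-one, via alkylborane 13 (not isolated)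
Conditions: BH3·THF (1.1 equiv), THF, 0 °C; H2O2, pH 7 phosphate buffer, 0 °C to rt
Reagents that add atoms: hydrogen peroxide, OO
Why: Hydroboration–oxidation: borane adds syn from the exo face, away from the lactone bridge, with boron on the less substituted C5′ remote from the allylic oxygen, so C4′ (methyl cis to the C3′ oxygen) and C5′ (hydroxyl trans to it) are set together.

Step 10
Reactants: 14 (1R,3R,4S,5S,8R)-8-(benzyloxy)-3-hydroxy-4-methyl-6-oxabicyclo[3.2.1]octan-7-one
Product: 15 (1R,3R,4R,5S,8R)-8-(benzyloxy)-3-[(tert-butyldimethylsilyl)oxy]-4-methyl-6-oxabicyclo[3.2.1]octan-7-one (fragment 1)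
Conditions: TBSOTf, 2,6-lutidine, CH2Cl2, −78 to 0 °C
Reagents that add atoms: tert-butyldimethylsilyl trifluoromethanesulfonate, CC(C)(C)[Si](C)(C)OS(=O)(=O)C(F)(F)F
Why: Silylation of the equatorial secondary alcohol with the silyl triflate; the C5′ oxygen is trans to C1′ and C3′ and so cannot later reach the C13 cation.

**Fragment 2: ring-A iodide**

Step 11
Reactants: 16 β-cyclocitral (2,6,6-trimethylcyclohex-1-ene-1-carbaldehyde); 17 propargyl bromide
Product: 19 1-(2,6,6-trimethylcyclohex-1-en-1-yl)but-3-yn-1-ol (racemic), via allenylzinc bromide 18 (not isolated)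
Conditions: Zn dust, THF, 0 °C to rt; aq NH4Cl
Reagents that add atoms: none
Why: Barbier propargylation: the allenylzinc reagent adds through its γ-carbon to the hindered aldehyde and gives the homopropargylic alcohol; C6 is formed racemic and is oxidised later.

Step 12
Reactants: 19 1-(2,6,6-trimethylcyclohex-1-en-1-yl)but-3-yn-1-ol
Product: 20 triethyl{[1-(2,6,6-trimethylcyclohex-1-en-1-yl)but-3-yn-1-yl]oxy}silane
Conditions: TESOTf, 2,6-lutidine, CH2Cl2, −78 °C
Reagents that add atoms: triethylsilyl trifluoromethanesulfonate, CC[Si](CC)(CC)OS(=O)(=O)C(F)(F)F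
Why: Silylation of the hindered secondary alcohol; the triethylsilyl group is chosen because it can later be removed beside the tert-butyldimethylsilyl ether.

Step 13
Reactants: 20 triethyl{[1-(2,6,6-trimethylcyclohex-1-en-1-yl)but-3-yn-1-yl]oxy}silane
Product: 23 (3E)-4-methyl-6-[(triethylsilyl)oxy]-6-(2,6,6-trimethylcyclohex-1-en-1-yl)hex-3-en-1-ol, via alkenylalane 21 (not isolated), via lithium alanate 22 (not isolated)
Conditions: AlMe3 (2.5 equiv), Cp2ZrCl2 (20 mol%), CH2Cl2, 0 °C to rt; n-BuLi, THF/hexanes, −78 °C; ethylene oxide, −78 to 0 °C; aq potassium sodium tartrate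
Reagents that add atoms: trimethylaluminium, C[Al](C)C; ethylene oxide, C1CO1
Why: Negishi carboalumination (zirconium-catalysed syn addition of methyl–aluminium with methyl on the internal carbon) gives the E-alkenylalane, and its ate complex opens ethylene oxide with retention, which fixes the E-C8=C9 alkene and adds C11 and C12.

Step 14
Reactants: 23 (3E)-4-methyl-6-[(triethylsilyl)oxy]-6-(2,6,6-trimethylcyclohex-1-en-1-yl)hex-3-en-1-ol
Product: 24 {[(3E)-6-iodo-3-methyl-1-(2,6,6-trimethylcyclohex-1-en-1-yl)hex-3-en-1-yl]oxy}triethylsilane (fragment 2)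
Conditions: I2, PPh3, imidazole, CH2Cl2, 0 °C
Reagents that add atoms: iodine, II
Why: Appel-type iodination of the primary alcohol under buffered conditions that leave the silyl ether.

**Union and precursor**

Step 15
Reactants: 24 {[(3E)-6-iodo-3-methyl-1-(2,6,6-trimethylcyclohex-1-en-1-yl)hex-3-en-1-yl]oxy}triethylsilane; 15 ring-E lactone
Product: 26 (4E)-1-[(1R,2R,3S,4R,5R)-2-(benzyloxy)-5-(tert-butyldimethylsilyloxy)-3-hydroxy-4-methylcyclohexyl]-5-methyl-7-(triethylsilyloxy)-7-(2,6,6-trimethylcyclohex-1-en-1-yl)hept-4-en-1-one (C13 ketone in equilibrium with its bicyclic lactol; both C6 epimers), via alkyllithium 25 (not isolated)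
Conditions: t-BuLi (2.1 equiv), Et2O/pentane, −78 °C; 15 in THF, −78 °C; aq NH4Cl
Reagents that add atoms: none
Why: Lithium–iodine exchange and acyl substitution on the lactone, which has no enolisable α-hydrogen (bridgehead C1′) and whose tetrahedral lithium lactolate survives at −78 °C, so a single addition gives the C13 ketone with the C3′ hydroxyl set free.

Step 16
Reactants: 26 C13 ketone
Product: 27 C13-methylidene compound (as 26 with C13=C14H2 in place of the ketone; ring E 1′S,2′R,3′S,4′R,5′R; free C3′ hydroxyl; C6 triethylsilyl ether)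
Conditions: Ph3PCH3Br (4 equiv), KOtBu (3.8 equiv), THF, 0 °C to rt
Reagents that add atoms: methyltriphenylphosphonium bromide, C[P+](c1ccccc1)(c1ccccc1)c1ccccc1.[Br-]
Why: Wittig methylenation of the ketone, which reacts from the open form of its lactol; excess ylide at low temperature is used to outrun enolisation towards C1′.

Step 17
Reactants: 27 C13-methylidene compound
Product: 28 diol (as 27 with free C6 hydroxyl)
Conditions: PPTS (cat.), MeOH/CH2Cl2, 0 °C to rt
Reagents that add atoms: none
Why: Acid-catalysed methanolysis removes the triethylsilyl ether selectively, the secondary tert-butyldimethylsilyl ether being far slower under these conditions.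

Step 18
Reactants: 28 diol
Product: 29 (3E)-7-[(1S,2R,3S,4R,5R)-2-(benzyloxy)-5-(tert-butyldimethylsilyloxy)-3-hydroxy-4-methylcyclohexyl]-3-methyl-1-(2,6,6-trimethylcyclohex-1-en-1-yl)octa-3,7-dien-1-one (trienone precursor)
Conditions: activated MnO2 (excess), CH2Cl2, rt
Reagents that add atoms: none
Why: Allylic oxidation with MnO2 is chemoselective for the C6 carbinol next to the ring alkene, leaves the saturated C3′ carbinol, and is neutral, so the C8=C9 alkene stays out of conjugation.

**Key step**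

Step 19
Reactants: 29 trienone precursor
Product: 32 pentacyclic 6-ketone (trans-anti-trans tricycle: 5α-H, 8β-methyl, 9α-H, 10β-methyl; spiro C13 with the ether oxygen axial and β; oxolane bridging C1′ and C3′ of ring E; 2′-benzyloxy, 4′-methyl, 5′-silyloxy), via aluminium enolate 30 (not isolated), via cis-fused ketone 31 (not isolated)
Conditions: MeAlCl2 (3 equiv), CH2Cl2, −78 to 0 °C; aq NaHCO3; NaOMe (cat.), MeOH, rt; chromatography
Reagents that add atoms: none
Why: Proposed new method: MeAlCl2 first turns the C3′ hydroxyl into an aluminium alkoxide (methane is lost) and a second equivalent binds the C6 carbonyl of the twisted enone, so that C10 becomes a tertiary, oxyallyl-type cation; C9 of the E-C8=C9 alkene adds to C10 (ring B, 6-endo, chair), C14 of the 1,1-disubstituted alkene adds to the C8 cation (ring C, 6-endo, chair) and the C3′ oxygen traps the C13 cation (oxolane, 5-exo), leaving an aluminium enolate. The closest known reactions are the acid-mediated cyclialkylation of benzyl 2,6,6-trimethylcyclohexenyl ketones to tricyclic 6-ketones, alkylaluminium-halide-initiated enone–olefin cyclisations, and the hydroxyl-terminated cyclisation of monocyclic homofarnesol-type polyenes to ambroxide-type ethers; an alkene chain on an enone initiator that ends in a hydroxyl has not been shown. Chair–chair folding of the E-alkene sets C10, C9 and C8 (10-methyl and 9-H anti, C14 equatorial on C8), C13 takes the ether oxygen axial because the tertiary ether can re-ionise under the Lewis acid, which keeps the bulky ring-E carbon equatorial, and C5 is set by protonation of the enolate followed by base equilibration to the trans-fused ketone. The step needs initiation at the enone only, which the substrate secures because the carbonyl is its only strongly Lewis-basic site and the aprotic, proton-scavenging Lewis acid cannot protonate the C13=C14 alkene next to the hydroxyl; it needs the C3′ oxygen as sole terminator, which is secured by its cis-1,3 relation to C13, whereas the C5′ silyl ether is trans and the C2′ benzyl ether would have to close a four-membered ring. The sense of folding relative to ring E is not fixed by the substrate, so the diastereomer with the mirror-image tricycle is expected beside 32 and is removed by chromatography.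

**Endgame**

Step 20
Reactants: 32 pentacyclic 6-ketone
Product: 33 6β-alcohol (axial hydroxyl on C6; otherwise as 32)
Conditions: LiAlH4, THF, 0 °C; aq NaOH work-up
Reagents that add atoms: none
Why: Hydride reduction of the ketone from the open α-face (the β-face is blocked by the axial methyls on C4, C8 and C10) gives the axial 6β-alcohol.

Step 21
Reactants: 33 6β-alcohol
Product: 34 6β-acetate (2′-benzyloxy, 5′-silyloxy)
Conditions: Ac2O, DMAP, Et3N, CH2Cl2, 40 °C
Reagents that add atoms: acetic anhydride, CC(=O)OC(C)=O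
Why: Nucleophile-catalysed acetylation (DMAP) of the hindered axial alcohol, driven with excess anhydride and gentle heating.

Step 22
Reactants: 34 6β-acetate
Product: 35 5′-alcohol (6β-acetate, 2′-benzyloxy)
Conditions: HF·pyridine, pyridine, THF, 0 °C to rt
Reagents that add atoms: none
Why: Fluoride-mediated desilylation of the C5′ ether under buffered, slightly acidic conditions that leave the acetate and the benzyl ether.

Step 23
Reactants: 35 5′-alcohol
Product: 36 5′-ketone (6β-acetate, 2′-benzyloxy)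
Conditions: Dess–Martin periodinane, CH2Cl2, rt
Reagents that add atoms: none
Why: Dess–Martin oxidation under neutral conditions gives the β-alkoxy ketone without base, so C4′ (equatorial methyl) is not epimerised and the ether is not lost by β-elimination.

Step 24
Reactants: 36 5′-ketone
Product: 37 CNP0188572.2 (target)
Conditions: H2 (1 atm), Pd/C, EtOAc, rt
Reagents that add atoms: none
Why: Hydrogenolysis of the benzyl ether over palladium on carbon under neutral conditions, which leaves the ketone, the acetate and the ether.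

**Compound list**
1 | (E)-buta-1,3-dien-1-yl acetate | CC(=O)O/C=C/C=C | starting material
2 | 3-acryloyl-1,3-oxazolidin-2-one | C=CC(=O)N1CCOC1=O | starting material
3 | 3-[(1R,2S)-2-acetoxycyclohex-3-ene-1-carbonyl]-1,3-oxazolidin-2-one | O=C(N1CCOC1=O)[C@@H]1CCC=C[C@@H]1OC(C)=O | intermediate
4 | (1R,2S)-2-hydroxycyclohex-3-ene-1-carboxylic acid | OC(=O)[C@@H]1CCC=C[C@@H]1O | intermediate
5 | benzyl (1R,2S)-2-(benzyloxy)cyclohex-3-ene-1-carboxylate | O=C(OCc1ccccc1)[C@@H]1CCC=C[C@@H]1OCc1ccccc1 | intermediate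
6 | benzyl 2-(benzyloxy)-3,4-epoxycyclohexane-1-carboxylate (epoxide trans to the cis ester and benzyloxy groups) | O=C(OCc1ccccc1)[C@@H]1CC[C@H]2O[C@H]2[C@@H]1OCc1ccccc1 | intermediate
7 | epoxy acid from 6 | OC(=O)[C@@H]1CC[C@H]2O[C@H]2[C@@H]1OCc1ccccc1 | intermediate
8 | (1R,4R,5S,8R)-8-(benzyloxy)-4-hydroxy-6-oxabicyclo[3.2.1]octan-7-one | O=C1[C@@H]2CC[C@@H](O)[C@H](O1)[C@@H]2OCc1ccccc1 | intermediate
9 | (1R,5R,8R)-8-(benzyloxy)-6-oxabicyclo[3.2.1]octane-4,7-dione | O=C1[C@@H]2CCC(=O)[C@H](O1)[C@@H]2OCc1ccccc1 | intermediate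
10 | potassium enolate of 9 | O=C1[C@@H]2CC=C([O-])[C@H](O1)[C@@H]2OCc1ccccc1.[K+] | intermediate
11 | (1R,5R,8R)-8-(benzyloxy)-7-oxo-6-oxabicyclo[3.2.1]oct-3-en-4-yl trifluoromethanesulfonate | O=C1[C@@H]2CC=C(OS(=O)(=O)C(F)(F)F)[C@H](O1)[C@@H]2OCc1ccccc1 | intermediate
12 | (1R,5S,8R)-8-(benzyloxy)-4-methyl-6-oxabicyclo[3.2.1]oct-3-en-7-one | O=C1[C@@H]2CC=C(C)[C@H](O1)[C@@H]2OCc1ccccc1 | intermediate
13 | exo C5′ alkylborane from 12 | O=C1[C@@H]2C[C@@H](B)[C@H](C)[C@H](O1)[C@@H]2OCc1ccccc1 | intermediate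
14 | (1R,3R,4S,5S,8R)-8-(benzyloxy)-3-hydroxy-4-methyl-6-oxabicyclo[3.2.1]octan-7-one | O=C1[C@@H]2C[C@@H](O)[C@H](C)[C@H](O1)[C@@H]2OCc1ccccc1 | intermediate
15 | (1R,3R,4R,5S,8R)-8-(benzyloxy)-3-[(tert-butyldimethylsilyl)oxy]-4-methyl-6-oxabicyclo[3.2.1]octan-7-one | O=C1[C@@H]2C[C@@H](O[Si](C)(C)C(C)(C)C)[C@H](C)[C@H](O1)[C@@H]2OCc1ccccc1 | intermediate
16 | β-cyclocitral | CC1=C(C=O)C(C)(C)CCC1 | starting material
17 | propargyl bromide | C#CCBr | starting material
18 | allenylzinc bromide | C=C=C[Zn]Br | intermediate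
19 | 1-(2,6,6-trimethylcyclohex-1-en-1-yl)but-3-yn-1-ol (racemic) | CC1=C(C(O)CC#C)C(C)(C)CCC1 | intermediate
20 | triethyl{[1-(2,6,6-trimethylcyclohex-1-en-1-yl)but-3-yn-1-yl]oxy}silane (racemic) | CC1=C(C(CC#C)O[Si](CC)(CC)CC)C(C)(C)CCC1 | intermediate
21 | (E)-alkenyl(dimethyl)alane from 20 | CC1=C(C(C/C(C)=C/[Al](C)C)O[Si](CC)(CC)CC)C(C)(C)CCC1 | intermediate
22 | lithium butyl(dimethyl)alkenylalanate | CC1=C(C(C/C(C)=C/[Al-](C)(C)CCCC)O[Si](CC)(CC)CC)C(C)(C)CCC1.[Li+] | intermediate
23 | (3E)-4-methyl-6-[(triethylsilyl)oxy]-6-(2,6,6-trimethylcyclohex-1-en-1-yl)hex-3-en-1-ol | CC1=C(C(C/C(C)=C/CCO)O[Si](CC)(CC)CC)C(C)(C)CCC1 | intermediate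
24 | {[(3E)-6-iodo-3-methyl-1-(2,6,6-trimethylcyclohex-1-en-1-yl)hex-3-en-1-yl]oxy}triethylsilane | CC1=C(C(C/C(C)=C/CCI)O[Si](CC)(CC)CC)C(C)(C)CCC1 | intermediate
25 | alkyllithium from 24 | CC1=C(C(C/C(C)=C/CC[Li])O[Si](CC)(CC)CC)C(C)(C)CCC1 | intermediate
26 | C13 ketone (open form of the lactol; both C6 epimers) | CC1=C(C(C/C(C)=C/CCC(=O)[C@@H]2C[C@@H](O[Si](C)(C)C(C)(C)C)[C@H](C)[C@H](O)[C@@H]2OCc2ccccc2)O[Si](CC)(CC)CC)C(C)(C)CCC1 | intermediate
27 | C13-methylidene compound, C6 triethylsilyl ether | CC1=C(C(C/C(C)=C/CCC(=C)[C@@H]2C[C@@H](O[Si](C)(C)C(C)(C)C)[C@H](C)[C@H](O)[C@@H]2OCc2ccccc2)O[Si](CC)(CC)CC)C(C)(C)CCC1 | intermediate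
28 | diol (free C6 and C3′ hydroxyls) | CC1=C(C(O)C/C(C)=C/CCC(=C)[C@@H]2C[C@@H](O[Si](C)(C)C(C)(C)C)[C@H](C)[C@H](O)[C@@H]2OCc2ccccc2)C(C)(C)CCC1 | intermediate
29 | trienone precursor | CC1=C(C(=O)C/C(C)=C/CCC(=C)[C@@H]2C[C@@H](O[Si](C)(C)C(C)(C)C)[C@H](C)[C@H](O)[C@@H]2OCc2ccccc2)C(C)(C)CCC1 | intermediate
30 | chloro(methyl)aluminium enolate of the cyclised ketone | C[Al](Cl)OC=1C[C@]2(C)C[C@]3(CC[C@H]2[C@]2(C)CCCC(C)(C)C=12)O[C@@H]1[C@H](OCc4ccccc4)[C@H]3C[C@@H](O[Si](C)(C)C(C)(C)C)[C@@H]1C | intermediate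
31 | cis-fused (5β-H) ketone | O=C1C[C@]2(C)C[C@]3(CC[C@H]2[C@]2(C)CCCC(C)(C)[C@H]12)O[C@@H]1[C@H](OCc4ccccc4)[C@H]3C[C@@H](O[Si](C)(C)C(C)(C)C)[C@@H]1C | intermediate
32 | pentacyclic 6-ketone spiroether | O=C1C[C@]2(C)C[C@]3(CC[C@H]2[C@]2(C)CCCC(C)(C)[C@@H]12)O[C@@H]1[C@H](OCc4ccccc4)[C@H]3C[C@@H](O[Si](C)(C)C(C)(C)C)[C@@H]1C | intermediate
33 | 6β-alcohol | O[C@H]1C[C@]2(C)C[C@]3(CC[C@H]2[C@]2(C)CCCC(C)(C)[C@@H]12)O[C@@H]1[C@H](OCc4ccccc4)[C@H]3C[C@@H](O[Si](C)(C)C(C)(C)C)[C@@H]1C | intermediate
34 | 6β-acetate | CC(=O)O[C@H]1C[C@]2(C)C[C@]3(CC[C@H]2[C@]2(C)CCCC(C)(C)[C@@H]12)O[C@@H]1[C@H](OCc4ccccc4)[C@H]3C[C@@H](O[Si](C)(C)C(C)(C)C)[C@@H]1C | intermediate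
35 | 5′-alcohol | CC(=O)O[C@H]1C[C@]2(C)C[C@]3(CC[C@H]2[C@]2(C)CCCC(C)(C)[C@@H]12)O[C@@H]1[C@H](OCc4ccccc4)[C@H]3C[C@@H](O)[C@@H]1C | intermediate
36 | 5′-ketone, 2′-benzyl ether | CC(=O)O[C@H]1C[C@]2(C)C[C@]3(CC[C@H]2[C@]2(C)CCCC(C)(C)[C@@H]12)O[C@@H]1[C@H](OCc4ccccc4)[C@H]3CC(=O)[C@@H]1C | intermediate
37 | CNP0188572.2 | CC(=O)O[C@H]1C[C@]2(C)C[C@]3(CC[C@H]2[C@]2(C)CCCC(C)(C)[C@@H]12)O[C@@H]1[C@H](O)[C@H]3CC(=O)[C@@H]1C | target

**Totals and risks**

Total steps: 24. Longest linear sequence: 20 (steps 1–10 and 15–24).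

Steps most likely to fail:

1. Step 19 (key step). The Lewis acid may fail to ionise the twisted enone, the C8=C9 alkene may migrate into conjugation with the ketone before it can add, or the C3′ oxygen may add early to the C13=C14 alkene; folding is also not steered by ring E. Fallback (known chemistry): it sets out from diol 28. SnCl4 in CH2Cl2 at −78 °C ionises the allylic C6 alcohol to the C6–C5–C10 allyl cation, an allylic-cation-initiated polyene cyclisation of a well-known type; C9 adds to C10, C14 to C8 and the C3′ hydroxyl to C13, which should give the 5-ene spiroether F1. Hydroboration–oxidation (BH3·THF; then H2O2, NaOH) from the α-face should give the 5α-H 6α-alcohol F2, and Dess–Martin oxidation gives ketone 32, where the route is rejoined.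

2. Step 16. The ylide may act as a base on the open-chain ketone, with epimerisation at C1′ or loss of the benzyloxy group by β-elimination, or the lactol form may hold the carbonyl back. Fallback: a Peterson olefination that brings in C14 before C12; it sets out from lactone 15. Me3SiCH2Li (THF, −78 °C) opens the lactone to the α-silyl ketone F3; the organocerium reagent made from alkyllithium 25 and CeCl3 adds to it to give the β-hydroxysilane F4; KH in THF then eliminates the silanolate and gives 27, where the route is rejoined.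

3. Step 18. The oxidation may stall because the allylic C6–H bond is twisted out of conjugation with the ring alkene, or the β,γ-alkene may move into conjugation on the oxidant. Fallback: it sets out from diol 28. Dess–Martin periodinane oxidises both carbinols to the diketone F5; NaBH4 (MeOH, −40 °C) then reduces only the C3′ cyclohexanone, from the face opposite the cis substituents on C1′, C2′ and C4′, which restores the all-cis alcohol and gives 29, where the route is rejoined; the C6 ketone, shielded by the fully substituted ring carbon, should be left.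

Further compounds
F1 | step 19 | 5-ene spiroether (C5=C6 alkene, otherwise as 32) | C=1C[C@]2(C)C[C@]3(CC[C@H]2[C@]2(C)CCCC(C)(C)C=12)O[C@@H]1[C@H](OCc4ccccc4)[C@H]3C[C@@H](O[Si](C)(C)C(C)(C)C)[C@@H]1C
F2 | step 19 | 5α-H 6α-alcohol | O[C@@H]1C[C@]2(C)C[C@]3(CC[C@H]2[C@]2(C)CCCC(C)(C)[C@@H]12)O[C@@H]1[C@H](OCc4ccccc4)[C@H]3C[C@@H](O[Si](C)(C)C(C)(C)C)[C@@H]1C
F3 | step 16 | α-silyl ketone | C[Si](C)(C)CC(=O)[C@@H]1C[C@@H](O[Si](C)(C)C(C)(C)C)[C@H](C)[C@H](O)[C@@H]1OCc1ccccc1
F4 | step 16 | β-hydroxysilane | CC1=C(C(C/C(C)=C/CCC(O)(C[Si](C)(C)C)[C@@H]2C[C@@H](O[Si](C)(C)C(C)(C)C)[C@H](C)[C@H](O)[C@@H]2OCc2ccccc2)O[Si](CC)(CC)CC)C(C)(C)CCC1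
F5 | step 18 | diketone | CC1=C(C(=O)C/C(C)=C/CCC(=C)[C@@H]2C[C@@H](O[Si](C)(C)C(C)(C)C)[C@H](C)C(=O)[C@@H]2OCc2ccccc2)C(C)(C)CCC1
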